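**Retrosynthetic overview**

- The strategy rests on ring A: C5, C6, C7 and C8 all carry oxygen (C5–O and C8–O para, C6/C7 vicinal methoxyls). These four carbons are the four carbons of dimethyl squarate, and the fusion bond C4a=C8a is the C3=C2 bond of a 2-aryl-4-pyranone (ring C).
- Last disconnections: the 4'-O-benzyl ether and the 5-O- and 8-O-methyl groups, giving the 5,8-hydroquinone.
- Ring A is opened at C8–C8a (6π closure of a dienylketene) back to a 4-hydroxy-4-(pyranon-3-yl)cyclobutenone. Its C4a–C5 bond comes from addition of a 5-magnesiated 2-arylpyranone to dimethyl squarate.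
- Ring C comes from a crossed Claisen condensation of O-benzylsyringoyl chloride with 4-methoxybutenone and acid closure. The iodine is put on the butenone before the condensation, so its position (pyranone C5) is fixed by construction and not by a late halogenation that could also attack C3 or the electron-rich aryl ring.
- Ring order: B (from syringic acid), then C (pyranone), then the appended cyclobutenone, then A last.

Key step: step 7

Remark: the target has no stereocentre and is achiral, so no enantiocontrol is required. Carbinol 13 is formed racemic and its centre is destroyed in step 7.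

**Route**

Step 1
Reactants: 1 syringic acid
Product: 3 4-benzyloxy-3,5-dimethoxybenzoic acid, via benzyl 4-benzyloxy-3,5-dimethoxybenzoate 2 (not isolated)
Conditions: BnBr (2.4 equiv), K2CO3, DMF, 60 °C; then 2 M NaOH, MeOH–THF, 65 °C; HCl to pH 2
Reagents that add atoms: benzyl bromide BrCc1ccccc1; sodium hydroxide [Na+].[OH-]
Why: Williamson O-benzylation of phenoxide and carboxylate followed by saponification of the benzyl ester leaves only the 4-OH masked, as a benzyl ether that tolerates amide base, catalytic acid, Grignard reagent, thermolysis and methylation and is removed last by hydrogenolysis.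

Step 2
Reactants: 3 4-benzyloxy-3,5-dimethoxybenzoic acid
Product: 4 4-benzyloxy-3,5-dimethoxybenzoyl chloride
Conditions: (COCl)2, cat. DMF, CH2Cl2, 0 °C to rt; evaporate, use crude
Reagents that add atoms: oxalyl chloride ClC(=O)C(Cl)=O
Why: Vilsmeier-catalysed acid chloride formation is mild enough for the benzyl ether and gives the acyl donor for the Claisen condensation.

Step 3
Reactants: 5 (E)-4-methoxybut-3-en-2-one
Product: 7 (Z)-3-iodo-4-methoxybut-3-en-2-one, via 4-chloro-3-iodo-4-methoxybutan-2-one 6 (not isolated)
Conditions: ICl (1.05 equiv), CH2Cl2, −78 °C; then Et3N (1.5 equiv), −78 to 0 °C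
Reagents that add atoms: iodine monochloride ClI
Why: Halogenation–dehydrohalogenation of a β-alkoxy enone (I+ to the nucleophilic α-carbon, chloride to the oxocarbenium carbon, then E1cB loss of HCl) places iodine on the only carbon that can become pyranone C5, and the alkene geometry is of no consequence because it is lost in step 5.

Step 4
Reactants: 7 (Z)-3-iodo-4-methoxybut-3-en-2-one; 4 4-benzyloxy-3,5-dimethoxybenzoyl chloride
Product: 9 (Z)-1-(4-benzyloxy-3,5-dimethoxyphenyl)-4-iodo-5-methoxypent-4-ene-1,3-dione, via lithium dienolate 8 (not isolated)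
Conditions: 7 (2.2 equiv), LiHMDS (2.2 equiv), THF, −78 °C; then 4 (1.0 equiv), −78 °C; aq. NH4Cl
Reagents that add atoms: none
Why: Crossed Claisen condensation in which the kinetic lithium enolate of the methyl ketone is C-acylated by the acid chloride and a second equivalent of enolate takes up the proton of the more acidic 1,3-diketone, with vinyl iodide and enol ether untouched by the hindered base at −78 °C.

Step 5
Reactants: 9 (Z)-1-(4-benzyloxy-3,5-dimethoxyphenyl)-4-iodo-5-methoxypent-4-ene-1,3-dione
Product: 10 2-(4-benzyloxy-3,5-dimethoxyphenyl)-5-iodo-4H-pyran-4-one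
Conditions: TFA (cat.), toluene, rt
Reagents that add atoms: none
Why: Acid-catalysed γ-pyrone closure, in which the diketone enol oxygen adds 6-endo to the protonated β-methoxy enone and methanol is lost, should give the pyranone with iodine necessarily at C5, and catalytic TFA at room temperature should leave the benzyl ether intact.

Step 6
Reactants: 10 2-(4-benzyloxy-3,5-dimethoxyphenyl)-5-iodo-4H-pyran-4-one; 11 dimethyl squarate
Product: 13 4-[6-(4-benzyloxy-3,5-dimethoxyphenyl)-4-oxo-4H-pyran-3-yl]-4-hydroxy-2,3-dimethoxycyclobut-2-en-1-one (racemic), via 5-chloromagnesio-2-arylpyran-4-one 12 (not isolated)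
Conditions: i-PrMgCl·LiCl (1.05 equiv), THF, −78 °C, 20 min; cannulate into 11 (1.3 equiv), THF, −78 °C; sat. NH4Cl at −78 °C; Et3N-deactivated silica
Reagents that add atoms: none
Why: Iodine–magnesium exchange on the electron-poor vinyl iodide gives a carbonyl-stabilised Grignard reagent that adds 1,2 to one of the two equivalent, strongly electrophilic carbonyls of the squarate ester, and the new carbinol centre is formed racemic and is erased in step 7.

Step 7
Reactants: 13 4-[6-(4-benzyloxy-3,5-dimethoxyphenyl)-4-oxo-4H-pyran-3-yl]-4-hydroxy-2,3-dimethoxycyclobut-2-en-1-one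
Product: 16 4'-benzyloxy-5,8-dihydroxy-3',5',6,7-tetramethoxyflavone, via (Z)-dienylketene 14 (not isolated), via 8a-H cyclohexadienone 15 (not isolated)
Conditions: PhMe (0.02 M, degassed), 110 °C, Ar; concentrate under Ar and use directly
Reagents that add atoms: none
Why: Proposed new method: thermal conrotatory 4π opening of the cyclobutenone C1–C4 bond should give dienylketene 14 with the donor OH turned outward and the pyranonyl arm inward, after which the ketene carbon bonds to the oxygen-bearing CH of the pyranone (C2 in the numbering of 13) in a 6π electrocyclization that forms C8–C8a and closes ring A as dienone 15, which enolises to the aromatic 5,8-hydroquinone. The closest known reaction type is the Moore ring expansion of 4-aryl-, 4-heteroaryl- and 4-alkenyl-4-hydroxycyclobutenones made from squarate esters, and what is new is a push–pull 4-pyranone C=C as the 2π arm. It should still close because the electrocyclization is pericyclic and makes little polar demand on the alkene, the enol O–H···O=C4 hydrogen bond holds the pyranone CH on the ketene side, and aromatisation of ring A restores the pyranone conjugation that 15 interrupts. Ring A is closed in a six-membered disrotatory 6π mode, and no stereocentre survives since the carbinol carbon and the transient C8a–H carbon both become sp2. The step needs torquoselectivity, secured by the outward preference of the hydroxyl, and site selectivity, secured because only that CH lies within six-ring reach of the ketene carbon while closure on the C4 carbonyl oxygen would need a seven-membered ring.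

Step 8
Reactants: 16 4'-benzyloxy-5,8-dihydroxy-3',5',6,7-tetramethoxyflavone
Product: 17 4'-benzyloxy-3',5,5',6,7,8-hexamethoxyflavone
Conditions: Me2SO4 (6 equiv), K2CO3 (8 equiv), acetone, reflux, Ar
Reagents that add atoms: dimethyl sulfate COS(=O)(=O)OC
Why: Exhaustive Williamson O-methylation under the forcing conditions that also alkylate the chelated 5-OH should convert both phenols, and exclusion of air keeps the hydroquinone dianion from oxidising to the 5,8-quinone.

Step 9
Reactants: 17 4'-benzyloxy-3',5,5',6,7,8-hexamethoxyflavone
Product: 18 4'-hydroxy-3',5,5',6,7,8-hexamethoxyflavone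
Conditions: H2 (1 atm), 10% Pd/C, EtOAc–MeOH, rt
Reagents that add atoms: none
Why: Catalytic hydrogenolysis should cleave the benzyl aryl ether selectively, since the conjugated flavone C2=C3 bond and the methyl ethers are not reduced at ambient pressure and temperature.

**Compound list**

1 | syringic acid | COc1cc(C(=O)O)cc(OC)c1O | starting material
2 | benzyl 4-benzyloxy-3,5-dimethoxybenzoate | COc1cc(C(=O)OCc2ccccc2)cc(OC)c1OCc1ccccc1 | intermediate
3 | 4-benzyloxy-3,5-dimethoxybenzoic acid | COc1cc(C(=O)O)cc(OC)c1OCc1ccccc1 | intermediate
4 | 4-benzyloxy-3,5-dimethoxybenzoyl chloride | COc1cc(C(=O)Cl)cc(OC)c1OCc1ccccc1 | intermediate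
5 | (E)-4-methoxybut-3-en-2-one | CO/C=C/C(C)=O | starting material
6 | 4-chloro-3-iodo-4-methoxybutan-2-one (diastereomer mixture, racemic) | COC(Cl)C(I)C(C)=O | intermediate
7 | (Z)-3-iodo-4-methoxybut-3-en-2-one | CO/C=C(\I)C(C)=O | intermediate
8 | lithium (Z)-3-iodo-4-methoxybuta-1,3-dien-2-olate | C=C(O[Li])/C(I)=C/OC | intermediate
9 | (Z)-1-(4-benzyloxy-3,5-dimethoxyphenyl)-4-iodo-5-methoxypent-4-ene-1,3-dione | CO/C=C(\I)C(=O)CC(=O)c1cc(OC)c(OCc2ccccc2)c(OC)c1 | intermediate
10 | 2-(4-benzyloxy-3,5-dimethoxyphenyl)-5-iodo-4H-pyran-4-one | COc1cc(-c2cc(=O)c(I)co2)cc(OC)c1OCc1ccccc1 | intermediate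
11 | dimethyl squarate (3,4-dimethoxycyclobut-3-ene-1,2-dione) | COC1=C(OC)C(=O)C1=O | starting material
12 | [6-(4-benzyloxy-3,5-dimethoxyphenyl)-4-oxo-4H-pyran-3-yl]magnesium chloride (LiCl complex) | COc1cc(-c2cc(=O)c([Mg]Cl)co2)cc(OC)c1OCc1ccccc1 | intermediate
13 | 4-[6-(4-benzyloxy-3,5-dimethoxyphenyl)-4-oxo-4H-pyran-3-yl]-4-hydroxy-2,3-dimethoxycyclobut-2-en-1-one (racemic) | COC1=C(OC)C(O)(c2coc(-c3cc(OC)c(OCc4ccccc4)c(OC)c3)cc2=O)C1=O | intermediate
14 | (Z)-4-[6-(4-benzyloxy-3,5-dimethoxyphenyl)-4-oxo-4H-pyran-3-yl]-4-hydroxy-2,3-dimethoxybuta-1,3-dien-1-one (dienylketene) | O=C=C(OC)/C(OC)=C(/O)c1coc(-c2cc(OC)c(OCc3ccccc3)c(OC)c2)cc1=O | intermediate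
15 | 2-(4-benzyloxy-3,5-dimethoxyphenyl)-5-hydroxy-6,7-dimethoxy-8aH-chromene-4,8-dione (racemic, transient) | O=C1C(OC)=C(OC)C(O)=C2C(=O)C=C(-c3cc(OC)c(OCc4ccccc4)c(OC)c3)OC12 | intermediate
16 | 4'-benzyloxy-5,8-dihydroxy-3',5',6,7-tetramethoxyflavone | COc1cc(-c2cc(=O)c3c(O)c(OC)c(OC)c(O)c3o2)cc(OC)c1OCc1ccccc1 | intermediate
17 | 4'-benzyloxy-3',5,5',6,7,8-hexamethoxyflavone | COc1cc(-c2cc(=O)c3c(OC)c(OC)c(OC)c(OC)c3o2)cc(OC)c1OCc1ccccc1 | intermediate
18 | 4'-hydroxy-3',5,5',6,7,8-hexamethoxyflavone | COc1cc(-c2cc(=O)c3c(OC)c(OC)c(OC)c(OC)c3o2)cc(OC)c1O | target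

**Step count**

Total: 9 steps. Longest linear sequence: 8 steps (1, 2, 4, 5, 6, 7, 8, 9 from syringic acid); step 3 is a one-step side branch.

**Steps most likely to fail**

Step 7 (Proposed new method). The dienylketene may not close onto the pyranone, because closure interrupts the vinylogous-ester conjugation of ring C. It could instead be consumed by lactonisation after inward rotation of the hydroxyl or by intermolecular ketene trapping. The hydroquinone may also be oxidised by air during handling. The fallback uses known flavone chemistry, sets out from acid chloride 4 and returns at 17. Acid chloride 4 would acylate 1-(2-hydroxy-3,4,5,6-tetramethoxyphenyl)ethanone F1 (bought in; pyridine, DMAP) to give 2-acetyl-3,4,5,6-tetramethoxyphenyl 4-benzyloxy-3,5-dimethoxybenzoate F2. Baker–Venkataraman acyl migration (KOH, pyridine, 50 °C) would give 1-(4-benzyloxy-3,5-dimethoxyphenyl)-3-(2-hydroxy-3,4,5,6-tetramethoxyphenyl)propane-1,3-dione F3. Cyclodehydration (p-TsOH, toluene, 90 °C) would close ring C and give 17, which is carried through step 9.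

Step 6. The magnesiated pyranone has the metal anti to the ring C–O bond and may ring-open by β-elimination to an ynone enolate before it adds to the squarate. Competing attack of the exchange reagent on the pyranone is a second possible loss. The fallback sets out from iodide 10 and squarate 11 and returns directly at 13. It replaces the polar Grignard addition by a nickel-catalysed chromium(II)-mediated Nozaki–Hiyama–Kishi coupling (CrCl2, cat. NiCl2, DMF–THF, rt). The alkenylchromium(III) species is non-basic and much less prone to β-alkoxide loss, and the strained squarate carbonyl is electrophilic enough to stand in for the usual aldehyde. No new compound is made on the way.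

Step 4. The dienolate of the iodo enone may lose HI (the vinylic H is anti to iodine) or undergo O-acylation, so that little diketone forms. The fallback sets out from 5 and 4 and returns at 10. The well-behaved lithium enolate of the parent 4-methoxybutenone 5 would be acylated with 4 to give (E)-1-(4-benzyloxy-3,5-dimethoxyphenyl)-5-methoxypent-4-ene-1,3-dione F4. Catalytic TFA in toluene would close it to 2-(4-benzyloxy-3,5-dimethoxyphenyl)-4H-pyran-4-one F5. Iodine would then be introduced at C5 by the amine-triggered α-iodination (I2, pyridine, DMAP, CHCl3). That reaction starts by conjugate addition at the unsubstituted C6, so it should spare C3 and the electron-rich aryl ring. The regiochemical question avoided in the main route would have to be checked at this point.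

**Further compounds**

F1 | step 7 | 1-(2-hydroxy-3,4,5,6-tetramethoxyphenyl)ethanone (bought in) | CC(=O)c1c(O)c(OC)c(OC)c(OC)c1OC
F2 | step 7 | 2-acetyl-3,4,5,6-tetramethoxyphenyl 4-benzyloxy-3,5-dimethoxybenzoate | CC(=O)c1c(OC)c(OC)c(OC)c(OC)c1OC(=O)c1cc(OC)c(OCc2ccccc2)c(OC)c1
F3 | step 7 | 1-(4-benzyloxy-3,5-dimethoxyphenyl)-3-(2-hydroxy-3,4,5,6-tetramethoxyphenyl)propane-1,3-dione | COc1cc(C(=O)CC(=O)c2c(O)c(OC)c(OC)c(OC)c2OC)cc(OC)c1OCc1ccccc1
F0 | step 6 | none | none
F4 | step 4 | (E)-1-(4-benzyloxy-3,5-dimethoxyphenyl)-5-methoxypent-4-ene-1,3-dione | CO/C=C/C(=O)CC(=O)c1cc(OC)c(OCc2ccccc2)c(OC)c1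
F5 | step 4 | 2-(4-benzyloxy-3,5-dimethoxyphenyl)-4H-pyran-4-one | COc1cc(-c2cc(=O)cco2)cc(OC)c1OCc1ccccc1
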